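**Retrosynthetic overview**
1. Target 25 ← desilylation ← 24 ← Evans–Tishchenko reduction of the macrocyclic C3‑hydroxy C1‑enone 23 (sets C1, installs the C3 acetate).
2. 23 ← nickel‑catalysed electroreductive acyl–vinyl ring closure (C1–C10 bond) of seco 2‑pyridyl ester / vinyl iodide 22; the ten‑membered ring is formed last.
3. 22 ← lactone ring, formed first, by indium Barbier allylation/lactonisation (C6–C7 bond, sets C6 and C7) of lactol 18 with allylic bromide 10.
4. 10 ← (S)‑glyceraldehyde acetonide 1 (C8) by Z‑iodo‑olefination, acylation with (S)‑2‑methylbutanoic anhydride 5, vinylalumination with methyl propiolate 8, SN2′ bromination.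
5. 18 ← L‑malic acid dioxolanone 11 (C3) by tetronic acid formation, triflation, Stille hydroxymethylation, silylation, partial reduction.

Assumption: atoms carry germacranolide numbers (C1 carbinol, C3 acetate carbon, C4=C5, C6 lactone carbinol, C7, C8 ester carbon, C9=C10, C11–C13 methylene lactone, C14 methyl, C15 hydroxymethyl), so the target is the (1S,3S,4Z,6S,7R,8R,9Z) 12,6‑olide; 1, 5, 8 and 11 are taken as commercial.

**Step 1**
Reactants: 1 (4S)-2,2-dimethyl-1,3-dioxolane-4-carbaldehyde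
Product: 2 (4R)-4-[(1Z)-2-iodoprop-1-en-1-yl]-2,2-dimethyl-1,3-dioxolane
Conditions: EtPPh3I, n-BuLi, THF, 25 °C; I2, −78 °C; NaN(SiMe3)2, −20 °C; then 1, −78 → −20 °C
Reagents that add atoms: ethyltriphenylphosphonium iodide CC[P+](c1ccccc1)(c1ccccc1)c1ccccc1.[I-]; iodine II
Why: Stork–Zhao iodo-olefination (Wittig reaction of the unstabilised α-iodo ylide) gives the (Z)-vinyl iodide with iodine cis to the future C8, whose configuration is bought with 1 and is not touched.

**Step 2**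
Reactants: 2 (4R)-4-[(1Z)-2-iodoprop-1-en-1-yl]-2,2-dimethyl-1,3-dioxolane
Product: 3 (2R,3Z)-4-iodopent-3-ene-1,2-diol
Conditions: AcOH/H2O (4:1), 40 °C
Reagents that add atoms: none
Why: Acid-catalysed acetal hydrolysis frees the 1,2-diol and leaves the vinyl iodide alone.

**Step 3**
Reactants: 3 (2R,3Z)-4-iodopent-3-ene-1,2-diol
Product: 4 (2R,3Z)-4-iodo-1-[(triethylsilyl)oxy]pent-3-en-2-ol
Conditions: Et3SiCl (1.05 equiv), imidazole, CH2Cl2, −78 → −30 °C
Reagents that add atoms: chlorotriethylsilane CC[Si](Cl)(CC)CC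
Why: Selective silyl ether formation, the primary hydroxyl reacting much faster than the allylic secondary one at low temperature.

**Step 4**
Reactants: 4 (2R,3Z)-4-iodo-1-[(triethylsilyl)oxy]pent-3-en-2-ol; 5 (2S)-2-methylbutanoic anhydride
Product: 6 (2R,3Z)-4-iodo-1-[(triethylsilyl)oxy]pent-3-en-2-yl (2S)-2-methylbutanoate
Conditions: DMAP (cat.), Et3N, CH2Cl2, 0 °C
Reagents that add atoms: none
Why: DMAP-catalysed acyl transfer to the only free hydroxyl installs the C8 ester, both stereocentres coming from purchased material.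

**Step 5**
Reactants: 6 (2R,3Z)-4-iodo-1-[(triethylsilyl)oxy]pent-3-en-2-yl (2S)-2-methylbutanoate
Product: 7 (2R,3Z)-4-iodo-1-oxopent-3-en-2-yl (2S)-2-methylbutanoate
Conditions: (COCl)2, DMSO, CH2Cl2, −78 → −40 °C; iPr2NEt, −78 °C; cold pH 7 work-up
Reagents that add atoms: none
Why: Swern oxidation converts a primary triethylsilyl ether directly into the aldehyde, and the hindered base at −78 °C keeps the α-acyloxy stereocentre intact.

**Step 6**
Reactants: 7 (2R,3Z)-4-iodo-1-oxopent-3-en-2-yl (2S)-2-methylbutanoate; 8 methyl prop-2-ynoate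
Product: 9 methyl (4R,5Z)-3-hydroxy-6-iodo-2-methylidene-4-{[(2S)-2-methylbutanoyl]oxy}hept-5-enoate (both C3 epimers)
Conditions: iBu2AlH, N-methylmorpholine N-oxide, THF, 0 °C, then 8; then 7, −78 → 0 °C
Reagents that add atoms: none
Why: Vinylalumination, in which 1,4-hydroalumination of the propiolate gives an α-aluminoacrylate that adds to the aldehyde, delivers the Morita–Baylis–Hillman-type adduct without base (the new carbinol centre is erased in step 7).

**Step 7**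
Reactants: 9 methyl (4R,5Z)-3-hydroxy-6-iodo-2-methylidene-4-{[(2S)-2-methylbutanoyl]oxy}hept-5-enoate
Product: 10 methyl (2Z,4S,5Z)-2-(bromomethyl)-6-iodo-4-{[(2S)-2-methylbutanoyl]oxy}hepta-2,5-dienoate
Conditions: NBS, Me2S, CH2Cl2, −20 → 0 °C
Reagents that add atoms: N-bromosuccinimide O=C1CCC(=O)N1Br
Why: Corey–Kim-type activation of the allylic alcohol and SN2′ attack of bromide give the favoured (Z)-2-(bromomethyl)enoate (the C8 label changes to S only because of CIP priorities).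

**Step 8**
Reactants: 11 2-[(4S)-2,2-dimethyl-5-oxo-1,3-dioxolan-4-yl]acetic acid
Product: 12 tert-butyl 2-[(4S)-2,2-dimethyl-5-oxo-1,3-dioxolan-4-yl]acetate
Conditions: tert-butyl 2,2,2-trichloroacetimidate, BF3·OEt2 (cat.), CH2Cl2/cyclohexane, 25 °C
Reagents that add atoms: tert-butyl 2,2,2-trichloroacetimidate CC(C)(C)OC(=N)C(Cl)(Cl)Cl
Why: Acid-catalysed imidate tert-butylation esterifies the free carboxyl and leaves the dioxolanone (the activated α-hydroxy acid) intact.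

**Step 9**
Reactants: 12 tert-butyl 2-[(4S)-2,2-dimethyl-5-oxo-1,3-dioxolan-4-yl]acetate
Product: 14 tert-butyl 2-[(2S)-3-hydroxy-5-oxo-2,5-dihydrofuran-2-yl]acetate, via open-chain keto ester 13 (not isolated)
Conditions: MeOAc, LiN(iPr)2 (2.2 equiv), THF, −78 °C; then 12, −78 → −20 °C; aq. HCl
Reagents that add atoms: methyl acetate COC(C)=O
Why: Claisen-type acylation of the acetate enolate by the dioxolanone, loss of acetone and Dieckmann-type lactonisation on acidification give the tetronic acid, the C3 stereocentre being that of L-malic acid.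

**Step 10**
Reactants: 14 tert-butyl 2-[(2S)-3-hydroxy-5-oxo-2,5-dihydrofuran-2-yl]acetate
Product: 15 tert-butyl 2-[(2S)-5-oxo-3-{[(trifluoromethyl)sulfonyl]oxy}-2,5-dihydrofuran-2-yl]acetate
Conditions: Tf2O, iPr2NEt, CH2Cl2, −78 °C
Reagents that add atoms: trifluoromethanesulfonic anhydride O=S(=O)(OS(=O)(=O)C(F)(F)F)C(F)(F)F
Why: O-sulfonylation of the vinylogous acid gives the enol triflate needed for cross-coupling.

**Step 11**
Reactants: 15 tert-butyl 2-[(2S)-5-oxo-3-{[(trifluoromethyl)sulfonyl]oxy}-2,5-dihydrofuran-2-yl]acetate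
Product: 16 tert-butyl 2-[(2S)-3-(hydroxymethyl)-5-oxo-2,5-dihydrofuran-2-yl]acetate
Conditions: Bu3SnCH2OH, Pd(PPh3)4 (5 mol%), LiCl, 1,4-dioxane, 90 °C
Reagents that add atoms: (tributylstannyl)methanol CCCC[Sn](CCCC)(CCCC)CO
Why: Stille cross-coupling of the enol triflate with the hydroxymethylstannane forms the C4–C15 bond on a ring that fixes the later 4Z geometry.

**Step 12**
Reactants: 16 tert-butyl 2-[(2S)-3-(hydroxymethyl)-5-oxo-2,5-dihydrofuran-2-yl]acetate
Product: 17 tert-butyl 2-[(2S)-3-({[tert-butyl(dimethyl)silyl]oxy}methyl)-5-oxo-2,5-dihydrofuran-2-yl]acetate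
Conditions: tBuMe2SiCl, imidazole, DMF, 0 °C
Reagents that add atoms: tert-butyl(chloro)dimethylsilane CC(C)(C)[Si](C)(C)Cl
Why: Standard silyl ether formation protects the C15 hydroxyl, which would otherwise lactonise onto the activated C1 ester later.

**Step 13**
Reactants: 17 tert-butyl 2-[(2S)-3-({[tert-butyl(dimethyl)silyl]oxy}methyl)-5-oxo-2,5-dihydrofuran-2-yl]acetate
Product: 18 tert-butyl 2-[(2S)-3-({[tert-butyl(dimethyl)silyl]oxy}methyl)-5-hydroxy-2,5-dihydrofuran-2-yl]acetate (both C5 epimers; used crude at once)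
Conditions: iBu2AlH (1.1 equiv), CH2Cl2, −78 °C; aq. potassium sodium tartrate
Reagents that add atoms: none
Why: Partial reduction stops at the aluminium hemiacetal, so the butenolide gives the lactol (the masked (Z)-4-hydroxy-enal) while the hindered tert-butyl ester is inert at −78 °C.

**Step 14**
Reactants: 18 tert-butyl 2-[(2S)-3-({[tert-butyl(dimethyl)silyl]oxy}methyl)-5-hydroxy-2,5-dihydrofuran-2-yl]acetate; 10 methyl (2Z,4S,5Z)-2-(bromomethyl)-6-iodo-4-{[(2S)-2-methylbutanoyl]oxy}hepta-2,5-dienoate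
Product: 20 tert-butyl (3S,4Z)-4-({[tert-butyl(dimethyl)silyl]oxy}methyl)-3-hydroxy-5-[(2S,3S)-3-[(1S,2Z)-3-iodo-1-{[(2S)-2-methylbutanoyl]oxy}but-2-en-1-yl]-4-methylidene-5-oxooxolan-2-yl]pent-4-enoate, via open-chain hydroxy diester 19 (not isolated)
Conditions: In powder (2 equiv), THF/H2O (1:1), 25 °C; then pyridinium p-toluenesulfonate (cat.), CH2Cl2, 25 °C
Reagents that add atoms: none
Why: Indium Barbier allylation of the open hydroxy-enal form of 18 through a chair (Zimmerman–Traxler) transition state gives the syn adduct, which lactonises to the cis C6/C7 α-methylene lactone; C7 is set by C8 (allylic strain puts C8–H in the alkene plane and the aldehyde adds anti to the bulky iodoalkenyl group) and C6 follows from the syn preference.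

**Step 15**
Reactants: 20 (seco tert-butyl ester)
Product: 21 (3S,4Z)-4-({[tert-butyl(dimethyl)silyl]oxy}methyl)-3-hydroxy-5-[(2S,3S)-3-[(1S,2Z)-3-iodo-1-{[(2S)-2-methylbutanoyl]oxy}but-2-en-1-yl]-4-methylidene-5-oxooxolan-2-yl]pent-4-enoic acid
Conditions: 85% aq. H3PO4, toluene, 25 °C
Reagents that add atoms: none
Why: Mild acidolysis cleaves the tert-butyl ester by alkyl–oxygen fission while the silyl ether, lactone and allylic ester survive.

**Step 16**
Reactants: 21 (seco acid)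
Product: 22 pyridin-2-yl (3S,4Z)-4-({[tert-butyl(dimethyl)silyl]oxy}methyl)-3-hydroxy-5-[(2S,3S)-3-[(1S,2Z)-3-iodo-1-{[(2S)-2-methylbutanoyl]oxy}but-2-en-1-yl]-4-methylidene-5-oxooxolan-2-yl]pent-4-enoate
Conditions: pyridin-2-ol, EDC·HCl, CH2Cl2, 0 °C
Reagents that add atoms: pyridin-2-ol Oc1ccccn1
Why: Carbodiimide esterification gives the 2-pyridyl active ester, the hindered secondary C3 hydroxyl not competing with pyridin-2-ol at 0 °C.

**Step 17**
Reactants: 22 (seco 2-pyridyl ester)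
Product: 23 (3S,4Z,6S,7R,8R,9Z)-15-{[tert-butyl(dimethyl)silyl]oxy}-3-hydroxy-8-{[(2S)-2-methylbutanoyl]oxy}-1-oxogermacra-4,9,11(13)-trien-12,6-olide
Conditions: NiBr2(dme) (20 mol%), 4,4′-di-tert-butyl-2,2′-bipyridine (24 mol%), NaI, N,N-dimethylacetamide, undivided cell, Zn anode, Ni-foam cathode, constant current 3 mA, 22 added over 10 h to 2 mM, 25 °C
Reagents that add atoms: none
Why: Proposed new method: cathodically generated zerovalent nickel–bipyridine inserts into the C–I bond of the (Z)-vinyl iodide with retention, reduction to the monovalent vinylnickel and chelation-assisted oxidative addition of the 2-pyridyl ester give an acyl(vinyl)nickel that reductively eliminates the C1–C10 bond, closing the ten-membered ring as the (9Z)-enone with the C3 hydroxyl left free; the closest known reaction type is the intermolecular nickel-catalysed (electro)reductive ketone synthesis from organic halides and activated carboxylic acid derivatives (acid chlorides, anhydrides, S-2-pyridyl thioesters).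

**Step 18**
Reactants: 23 (macrocyclic C3-hydroxy C1-enone)
Product: 24 (1S,3S,4Z,6S,7R,8R,9Z)-3-acetoxy-15-{[tert-butyl(dimethyl)silyl]oxy}-1-hydroxy-8-{[(2S)-2-methylbutanoyl]oxy}germacra-4,9,11(13)-trien-12,6-olide
Conditions: SmI2 (30 mol%, premixed with MeCHO), MeCHO (10 equiv), THF, −10 °C
Reagents that add atoms: acetaldehyde CC=O
Why: Evans–Tishchenko reduction, in which the samarium-bound hemiacetal formed from acetaldehyde on the C3 hydroxyl delivers hydride intramolecularly to the C1 ketone through a six-membered chair, gives the 1,3-anti (1S) alcohol and places the acetate on O3 in the same event.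

**Step 19**
Reactants: 24 (C15 silyl ether of the target)
Product: 25 (1S,3S,4Z,6S,7R,8R,9Z)-3-acetoxy-1,15-dihydroxy-8-{[(2S)-2-methylbutanoyl]oxy}germacra-4,9,11(13)-trien-12,6-olide (CNP0217661.3)
Conditions: HF·pyridine, pyridine, THF, 0 °C
Reagents that add atoms: none
Why: Buffered fluoride desilylation frees the C15 hydroxyl under weakly acidic conditions that avoid acetyl migration and conjugate addition to the α-methylene lactone.

**Compound list**
1 | (4S)-2,2-dimethyl-1,3-dioxolane-4-carbaldehyde | O=C[C@@H]1COC(C)(C)O1 | starting material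
2 | (4R)-4-[(1Z)-2-iodoprop-1-en-1-yl]-2,2-dimethyl-1,3-dioxolane | I/C(C)=C\[C@@H]1COC(C)(C)O1 | intermediate
3 | (2R,3Z)-4-iodopent-3-ene-1,2-diol | I/C(C)=C\[C@@H](O)CO | intermediate
4 | (2R,3Z)-4-iodo-1-[(triethylsilyl)oxy]pent-3-en-2-ol | I/C(C)=C\[C@@H](O)CO[Si](CC)(CC)CC | intermediate
5 | (2S)-2-methylbutanoic anhydride | CC[C@H](C)C(=O)OC(=O)[C@@H](C)CC | starting material
6 | (2R,3Z)-4-iodo-1-[(triethylsilyl)oxy]pent-3-en-2-yl (2S)-2-methylbutanoate | I/C(C)=C\[C@@H](OC(=O)[C@@H](C)CC)CO[Si](CC)(CC)CC | intermediate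
7 | (2R,3Z)-4-iodo-1-oxopent-3-en-2-yl (2S)-2-methylbutanoate | I/C(C)=C\[C@@H](OC(=O)[C@@H](C)CC)C=O | intermediate
8 | methyl prop-2-ynoate | C#CC(=O)OC | starting material
9 | methyl (4R,5Z)-3-hydroxy-6-iodo-2-methylidene-4-{[(2S)-2-methylbutanoyl]oxy}hept-5-enoate (C3 epimers) | I/C(C)=C\[C@@H](OC(=O)[C@@H](C)CC)C(O)C(=C)C(=O)OC | intermediate
10 | methyl (2Z,4S,5Z)-2-(bromomethyl)-6-iodo-4-{[(2S)-2-methylbutanoyl]oxy}hepta-2,5-dienoate | I/C(C)=C\[C@@H](OC(=O)[C@@H](C)CC)/C=C(\CBr)C(=O)OC | intermediate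
11 | 2-[(4S)-2,2-dimethyl-5-oxo-1,3-dioxolan-4-yl]acetic acid | CC1(C)OC(=O)[C@H](CC(=O)O)O1 | starting material
12 | tert-butyl 2-[(4S)-2,2-dimethyl-5-oxo-1,3-dioxolan-4-yl]acetate | CC1(C)OC(=O)[C@H](CC(=O)OC(C)(C)C)O1 | intermediate
13 | 6-tert-butyl 1-methyl (4S)-4-hydroxy-3-oxohexanedioate (open-chain keto ester) | COC(=O)CC(=O)[C@@H](O)CC(=O)OC(C)(C)C | intermediate
14 | tert-butyl 2-[(2S)-3-hydroxy-5-oxo-2,5-dihydrofuran-2-yl]acetate | O=C1C=C(O)[C@H](CC(=O)OC(C)(C)C)O1 | intermediate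
15 | tert-butyl 2-[(2S)-5-oxo-3-{[(trifluoromethyl)sulfonyl]oxy}-2,5-dihydrofuran-2-yl]acetate | O=C1C=C(OS(=O)(=O)C(F)(F)F)[C@H](CC(=O)OC(C)(C)C)O1 | intermediate
16 | tert-butyl 2-[(2S)-3-(hydroxymethyl)-5-oxo-2,5-dihydrofuran-2-yl]acetate | O=C1C=C(CO)[C@H](CC(=O)OC(C)(C)C)O1 | intermediate
17 | tert-butyl 2-[(2S)-3-({[tert-butyl(dimethyl)silyl]oxy}methyl)-5-oxo-2,5-dihydrofuran-2-yl]acetate | O=C1C=C(CO[Si](C)(C)C(C)(C)C)[C@H](CC(=O)OC(C)(C)C)O1 | intermediate
18 | tert-butyl 2-[(2S)-3-({[tert-butyl(dimethyl)silyl]oxy}methyl)-5-hydroxy-2,5-dihydrofuran-2-yl]acetate (C5 epimers) | OC1C=C(CO[Si](C)(C)C(C)(C)C)[C@H](CC(=O)OC(C)(C)C)O1 | intermediate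
19 | 9-tert-butyl 1-methyl (3S,4S,5Z,7S)-6-({[tert-butyl(dimethyl)silyl]oxy}methyl)-4,7-dihydroxy-3-[(1S,2Z)-3-iodo-1-{[(2S)-2-methylbutanoyl]oxy}but-2-en-1-yl]-2-methylidenenon-5-enedioate (open-chain hydroxy diester) | COC(=O)C(=C)[C@@H]([C@@H](O)/C=C(/CO[Si](C)(C)C(C)(C)C)[C@@H](O)CC(=O)OC(C)(C)C)[C@H](OC(=O)[C@@H](C)CC)/C=C(/C)I | intermediate
20 | tert-butyl (3S,4Z)-4-({[tert-butyl(dimethyl)silyl]oxy}methyl)-3-hydroxy-5-[(2S,3S)-3-[(1S,2Z)-3-iodo-1-{[(2S)-2-methylbutanoyl]oxy}but-2-en-1-yl]-4-methylidene-5-oxooxolan-2-yl]pent-4-enoate (seco ester; C3, C6, C7, C8 arranged in space as in the target) | C=C1C(=O)O[C@@H](/C=C(/CO[Si](C)(C)C(C)(C)C)[C@@H](O)CC(=O)OC(C)(C)C)[C@H]1[C@H](OC(=O)[C@@H](C)CC)/C=C(/C)I | intermediate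
21 | (3S,4Z)-4-({[tert-butyl(dimethyl)silyl]oxy}methyl)-3-hydroxy-5-[(2S,3S)-3-[(1S,2Z)-3-iodo-1-{[(2S)-2-methylbutanoyl]oxy}but-2-en-1-yl]-4-methylidene-5-oxooxolan-2-yl]pent-4-enoic acid (seco acid) | C=C1C(=O)O[C@@H](/C=C(/CO[Si](C)(C)C(C)(C)C)[C@@H](O)CC(=O)O)[C@H]1[C@H](OC(=O)[C@@H](C)CC)/C=C(/C)I | intermediate
22 | pyridin-2-yl ester of seco acid 21 | C=C1C(=O)O[C@@H](/C=C(/CO[Si](C)(C)C(C)(C)C)[C@@H](O)CC(=O)Oc2ccccn2)[C@H]1[C@H](OC(=O)[C@@H](C)CC)/C=C(/C)I | intermediate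
23 | (3S,4Z,6S,7R,8R,9Z)-15-{[tert-butyl(dimethyl)silyl]oxy}-3-hydroxy-8-{[(2S)-2-methylbutanoyl]oxy}-1-oxogermacra-4,9,11(13)-trien-12,6-olide | C=C1C(=O)O[C@H]2/C=C(/CO[Si](C)(C)C(C)(C)C)[C@@H](O)CC(=O)/C(C)=C\[C@@H](OC(=O)[C@@H](C)CC)[C@@H]12 | intermediate
24 | (1S,3S,4Z,6S,7R,8R,9Z)-3-acetoxy-15-{[tert-butyl(dimethyl)silyl]oxy}-1-hydroxy-8-{[(2S)-2-methylbutanoyl]oxy}germacra-4,9,11(13)-trien-12,6-olide | C=C1C(=O)O[C@H]2/C=C(/CO[Si](C)(C)C(C)(C)C)[C@@H](OC(C)=O)C[C@H](O)/C(C)=C\[C@@H](OC(=O)[C@@H](C)CC)[C@@H]12 | intermediate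
25 | (1S,3S,4Z,6S,7R,8R,9Z)-3-acetoxy-1,15-dihydroxy-8-{[(2S)-2-methylbutanoyl]oxy}germacra-4,9,11(13)-trien-12,6-olide (CNP0217661.3) | C=C1C(=O)O[C@H]2/C=C(/CO)[C@@H](OC(C)=O)C[C@H](O)/C(C)=C\[C@@H](OC(=O)[C@@H](C)CC)[C@@H]12 | target

**Totals**
Total step count: 19. Longest linear sequence: 13 steps (steps 1–7, then 14–19); the other branch (steps 8–13) has 6 steps before the union.

**Three steps most likely to fail**

Step 17 (proposed new ring closure). Likely failure modes are conjugate addition of the vinylnickel to the α-methylene lactone, nickel insertion into the allylic C8 ester, and oligomerisation. The fallback uses known chemistry, sets out from seco acid 21 and comes back at 23. Silylation with excess Et3SiCl/imidazole followed by aqueous work-up (which hydrolyses the silyl ester) gives the C3 triethylsilyl ether of the seco acid F1. BH3·SMe2 in THF at −10 °C reduces the acid to the seco C1 primary alcohol F2, and Dess–Martin periodinane gives the seco C1 aldehyde F3. A Nozaki–Hiyama–Kishi macrocyclisation (CrCl2, NiCl2 1 mol%, DMSO/THF, high dilution) closes the ring to the macrocyclic C1 allylic alcohol F4 as an epimer mixture. Dess–Martin periodinane then gives the C3-silylated macrocyclic enone F5, and pyridinium p-toluenesulfonate in MeOH at 0 °C removes the triethylsilyl group to give 23.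

Step 14 (Barbier allylation on the lactol). Likely failure modes are acid-promoted dehydration of lactol 18 to a furan, 1,4-elimination of the C8 acyloxy group from the allylindium, and weak facial control. The fallback avoids the lactol, sets out from 18 and comes back at 20. NaBH4 in MeOH at 0 °C gives the (Z)-ene-diol F6, and Et3SiCl (2.5 equiv)/imidazole gives the bis(triethylsilyl) ether F7. Swern oxidation, which attacks only the primary silyl ether, gives the acyclic C3-silylated (Z)-enal F8. Anhydrous Nozaki–Hiyama allylation with bromide 10 (CrCl2, THF, 25 °C) followed by acid-catalysed lactonisation gives the C3 triethylsilyl ether of the seco ester F9, and pyridinium p-toluenesulfonate in MeOH gives 20.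

Step 9 (tetronic acid formation). The basic enolate may deprotonate the dioxolanone at C3 (racemisation) or trigger β-elimination. The fallback is a neutral intramolecular Wittig route, sets out from 12 and comes back at 14. Benzyl alcohol with catalytic BnOLi opens the dioxolanone to 1-benzyl 4-tert-butyl (2S)-2-hydroxybutanedioate F10. Ketenylidenetriphenylphosphorane (Ph3P=C=C=O, toluene, 110 °C) adds to the hydroxyl and the resulting ylide olefinates the benzyl ester carbonyl to give the benzyl tetronate F11. Hydrogenolysis (H2, Pd/C, EtOAc) gives tetronic acid 14.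

**Further compounds**
F1 | step 17 | C3 triethylsilyl ether of seco acid 21 | C=C1C(=O)O[C@@H](/C=C(/CO[Si](C)(C)C(C)(C)C)[C@@H](O[Si](CC)(CC)CC)CC(=O)O)[C@H]1[C@H](OC(=O)[C@@H](C)CC)/C=C(/C)I
F2 | step 17 | seco C1 primary alcohol (C3 triethylsilyl ether) | C=C1C(=O)O[C@@H](/C=C(/CO[Si](C)(C)C(C)(C)C)[C@@H](O[Si](CC)(CC)CC)CCO)[C@H]1[C@H](OC(=O)[C@@H](C)CC)/C=C(/C)I
F3 | step 17 | seco C1 aldehyde (C3 triethylsilyl ether) | C=C1C(=O)O[C@@H](/C=C(/CO[Si](C)(C)C(C)(C)C)[C@@H](O[Si](CC)(CC)CC)CC=O)[C@H]1[C@H](OC(=O)[C@@H](C)CC)/C=C(/C)I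
F4 | step 17 | (3S,4Z,6S,7R,8R,9Z)-15-{[tert-butyl(dimethyl)silyl]oxy}-1-hydroxy-8-{[(2S)-2-methylbutanoyl]oxy}-3-[(triethylsilyl)oxy]germacra-4,9,11(13)-trien-12,6-olide (C1 epimers) | C=C1C(=O)O[C@H]2/C=C(/CO[Si](C)(C)C(C)(C)C)[C@@H](O[Si](CC)(CC)CC)CC(O)/C(C)=C\[C@@H](OC(=O)[C@@H](C)CC)[C@@H]12
F5 | step 17 | (3S,4Z,6S,7R,8R,9Z)-15-{[tert-butyl(dimethyl)silyl]oxy}-8-{[(2S)-2-methylbutanoyl]oxy}-1-oxo-3-[(triethylsilyl)oxy]germacra-4,9,11(13)-trien-12,6-olide | C=C1C(=O)O[C@H]2/C=C(/CO[Si](C)(C)C(C)(C)C)[C@@H](O[Si](CC)(CC)CC)CC(=O)/C(C)=C\[C@@H](OC(=O)[C@@H](C)CC)[C@@H]12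
F6 | step 14 | tert-butyl (3S,4Z)-4-({[tert-butyl(dimethyl)silyl]oxy}methyl)-3,6-dihydroxyhex-4-enoate | OC/C=C(/CO[Si](C)(C)C(C)(C)C)[C@@H](O)CC(=O)OC(C)(C)C
F7 | step 14 | tert-butyl (3S,4Z)-4-({[tert-butyl(dimethyl)silyl]oxy}methyl)-3,6-bis[(triethylsilyl)oxy]hex-4-enoate | CC[Si](CC)(CC)OC/C=C(/CO[Si](C)(C)C(C)(C)C)[C@@H](O[Si](CC)(CC)CC)CC(=O)OC(C)(C)C
F8 | step 14 | tert-butyl (3S,4Z)-4-({[tert-butyl(dimethyl)silyl]oxy}methyl)-6-oxo-3-[(triethylsilyl)oxy]hex-4-enoate | O=C/C=C(/CO[Si](C)(C)C(C)(C)C)[C@@H](O[Si](CC)(CC)CC)CC(=O)OC(C)(C)C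
F9 | step 14 | C3 triethylsilyl ether of seco ester 20 | C=C1C(=O)O[C@@H](/C=C(/CO[Si](C)(C)C(C)(C)C)[C@@H](O[Si](CC)(CC)CC)CC(=O)OC(C)(C)C)[C@H]1[C@H](OC(=O)[C@@H](C)CC)/C=C(/C)I
F10 | step 9 | 1-benzyl 4-tert-butyl (2S)-2-hydroxybutanedioate | O[C@@H](CC(=O)OC(C)(C)C)C(=O)OCc1ccccc1
F11 | step 9 | tert-butyl 2-[(2S)-3-(benzyloxy)-5-oxo-2,5-dihydrofuran-2-yl]acetate | O=C1C=C(OCc2ccccc2)[C@H](CC(=O)OC(C)(C)C)O1
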